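**Retrosynthetic overview**
1. Target ⇒ (1S,5R)-hydroxy tert-butyl ester: the last operation is a base-free acetylation of the tertiary alcohol followed by ester acidolysis in the same flask.
2. Hydroxycyclopentenone ⇒ 2,6-dialkyl-2H-pyran-3(6H)-one: key step, a catalytic enantioselective ring contraction (γ-dienolate ring opening, then aldol) that makes the carbocycle, the C–C bond and both stereocentres.
3. Pyranone ⇒ 2,5-disubstituted furylcarbinol: Achmatowicz oxidative ring expansion, then hemiketal reduction.
4. Furylcarbinol ⇒ furan + 1-bromo-6-chlorohexane + (Z)-hex-3-enal + tert-butyl acetate (two furan lithiations, one enolate alkylation).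
5. Ring order: furan (bought) → six-membered pyranone → five-membered carbocycle.

Assumption: the target is the (1S,5R) isomer on the cyclopentenyl numbering used below (acetoxy trans to the pentenyl group, Z alkene); (Z)-hex-3-enal is bought as its stabilised solution and distilled before use.

Catalyst A (step 6, not a numbered compound; stereocentre left unspecified in the SMILES): 1-[3,5-bis(trifluoromethyl)phenyl]-3-(3,3-dimethyl-1-{[tris(4-methoxyphenyl)-λ5-phosphanylidene]amino}butan-2-yl)thiourea, C36H38F6N3O3PS, SMILES COc1ccc(cc1)P(=NCC(NC(=S)Nc1cc(cc(c1)C(F)(F)F)C(F)(F)F)C(C)(C)C)(c1ccc(OC)cc1)c1ccc(OC)cc1. It is made beforehand from the tert-leucine-derived azido thiourea and P(4-MeOC6H4)3. The sense of induction is not predictable; the first run shows which catalyst enantiomer is needed.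

**Step 1**
Reactants: 1 furan; 2 1-bromo-6-chlorohexane
Product: 4 2-(6-chlorohexyl)furan, via 2-furyllithium 3 (not isolated)
Conditions: n-BuLi, THF, −78 → 0 °C; then 2, −78 °C → rt
Reagents that add atoms: none
Why: α-lithiation of furan followed by SN2 alkylation, selective for the bromide end of the dihalide because bromide is by far the better leaving group.

**Step 2**
Reactants: 4 2-(6-chlorohexyl)furan; 5 (Z)-hex-3-enal
Product: 7 (Z)-1-[5-(6-chlorohexyl)furan-2-yl]hex-3-en-1-ol (racemic), via 5-lithiated chlorohexylfuran 6 (not isolated)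
Conditions: n-BuLi, THF, −78 → 0 °C; then 5, −78 °C; H2O quench
Reagents that add atoms: none
Why: the free α-position of the 2-alkylfuran is lithiated while the primary chloride stays inert below 0 °C, and 1,2-addition to the aldehyde at −78 °C outruns enolisation; the racemic carbinol centre is erased later.

**Step 3**
Reactants: 7 (Z)-1-[5-(6-chlorohexyl)furan-2-yl]hex-3-en-1-ol; 8 tert-butyl acetate
Product: 10 tert-butyl 8-{5-[(Z)-1-hydroxyhex-3-en-1-yl]furan-2-yl}octanoate (racemic), via lithium enolate 9 (not isolated)
Conditions: LiN(i-Pr)2 (3.2 equiv), 8 (3 equiv), THF, −78 °C; then 7, NaI (20 mol %), DMPU, −78 °C → rt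
Reagents that add atoms: none
Why: ester enolate alkylation (SN2, iodide-catalysed activation of the primary chloride); the carbinol sits as its inert lithium alkoxide and the excess enolate covers that proton.

**Step 4**
Reactants: 10 tert-butyl 8-{5-[(Z)-1-hydroxyhex-3-en-1-yl]furan-2-yl}octanoate
Product: 11 tert-butyl 8-{2-hydroxy-5-oxo-6-[(Z)-pent-2-en-1-yl]-5,6-dihydro-2H-pyran-2-yl}octanoate (racemic anomer mixture)
Conditions: N-bromosuccinimide (1.0 equiv), NaHCO3, THF/H2O 4:1, 0 °C
Reagents that add atoms: water, O
Why: Achmatowicz rearrangement, an oxidative ring expansion: bromonium attack on the electron-rich furan (much faster than on the isolated Z-alkene), hydration and opening to the Z-enedione, then hemiketalisation by the carbinol oxygen gives the pyranone.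

**Step 5**
Reactants: 11 tert-butyl 8-{2-hydroxy-5-oxo-6-[(Z)-pent-2-en-1-yl]-5,6-dihydro-2H-pyran-2-yl}octanoate
Product: 12 tert-butyl 8-{5-oxo-6-[(Z)-pent-2-en-1-yl]-5,6-dihydro-2H-pyran-2-yl}octanoate (racemic cis/trans mixture)
Conditions: Et3SiH (5 equiv), TFA (10 equiv), CH2Cl2, −40 °C
Reagents that add atoms: none
Why: Kishi-type ionic hydrogenation: TFA ionises the tertiary hemiketal to a cyclic oxocarbenium ion that Et3SiH reduces; at −40 °C the tert-butyl ester, enone and Z-alkene survive, and the diastereomer ratio does not matter because both ring centres are erased in step 6.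

**Step 6**
Reactants: 12 tert-butyl 8-{5-oxo-6-[(Z)-pent-2-en-1-yl]-5,6-dihydro-2H-pyran-2-yl}octanoate
Product: 14 tert-butyl 8-{(1S,5R)-1-hydroxy-4-oxo-5-[(Z)-pent-2-en-1-yl]cyclopent-2-en-1-yl}octanoate, via ring-opened enedione enolate 13 (not isolated)
Conditions: catalyst A (10 mol %, enantiomer giving the (1S,5R) product), toluene (0.05 M), −20 °C; AcOH quench at −20 °C
Reagents that add atoms: none
Why: Proposed new method: the iminophosphorane superbase removes the γ-hydrogen at ring C2 (next to the ring oxygen, vinylogous to the ketone), the resulting 3-oxido-2H-pyran opens by C6–O scission to the Z-enedione enolate 13 whose nucleophilic carbon is fixed as the pentenyl-bearing one, and the thiourea and the protonated iminophosphorane hold the enolate and ketone oxygens for an intramolecular aldol that closes the cyclopentenone and sets C1 (S) and C5 (R), the pentenyl group ending anti to the catalyst-bound oxygen under kinetic control (competing deprotonation at C6 is reversible and only scrambles a centre that is erased anyway); closest known reaction types are the amine-mediated ring contraction of 6-alkoxy-2H-pyran-3(6H)-ones to hydroxycyclopentenones, the buffer-mediated aldol cyclisation of cis-enediones to 4-hydroxycyclopentenones, and iminophosphorane-catalysed enantioselective ketone aldol additions.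

**Step 7**
Reactants: 14 tert-butyl 8-{(1S,5R)-1-hydroxy-4-oxo-5-[(Z)-pent-2-en-1-yl]cyclopent-2-en-1-yl}octanoate
Product: 16 8-{(1S,5R)-1-acetoxy-4-oxo-5-[(Z)-pent-2-en-1-yl]cyclopent-2-en-1-yl}octanoic acid (CNP0348716.3), via tert-butyl ester acetate 15 (not isolated)
Conditions: Ac2O (1.5 equiv), Sc(OTf)3 (2 mol %), MeCN, −20 °C; then TFA/CH2Cl2 1:4, 0 °C; aqueous work-up
Reagents that add atoms: acetic anhydride, CC(=O)OC(C)=O
Why: Lewis-acid-catalysed acylation of the tertiary alcohol (base-free, so the epimerisable C5–H is untouched), then acidolysis of the tert-butyl ester with loss of isobutene; the tertiary acetate resists ionisation because its cation would sit next to the electron-poor enone.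

**Compound list**
1 | furan | c1ccoc1 | starting material
2 | 1-bromo-6-chlorohexane | ClCCCCCCBr | starting material
3 | 2-furyllithium | [Li]c1ccco1 | intermediate
4 | 2-(6-chlorohexyl)furan | ClCCCCCCc1ccco1 | intermediate
5 | (Z)-hex-3-enal | CC/C=C\CC=O | starting material
6 | [5-(6-chlorohexyl)furan-2-yl]lithium | [Li]c1ccc(CCCCCCCl)o1 | intermediate
7 | (Z)-1-[5-(6-chlorohexyl)furan-2-yl]hex-3-en-1-ol (racemic) | CC/C=C\CC(O)c1ccc(CCCCCCCl)o1 | intermediate
8 | tert-butyl acetate | CC(=O)OC(C)(C)C | starting material
9 | lithium enolate of tert-butyl acetate | C=C(O[Li])OC(C)(C)C | intermediate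
10 | tert-butyl 8-{5-[(Z)-1-hydroxyhex-3-en-1-yl]furan-2-yl}octanoate (racemic) | CC/C=C\CC(O)c1ccc(CCCCCCCC(=O)OC(C)(C)C)o1 | intermediate
11 | tert-butyl 8-{2-hydroxy-5-oxo-6-[(Z)-pent-2-en-1-yl]-5,6-dihydro-2H-pyran-2-yl}octanoate (racemic anomer mixture) | CC/C=C\CC1OC(O)(CCCCCCCC(=O)OC(C)(C)C)C=CC1=O | intermediate
12 | tert-butyl 8-{5-oxo-6-[(Z)-pent-2-en-1-yl]-5,6-dihydro-2H-pyran-2-yl}octanoate (racemic cis/trans mixture) | CC/C=C\CC1OC(CCCCCCCC(=O)OC(C)(C)C)C=CC1=O | intermediate
13 | C12–C13 enolate of tert-butyl (10Z,15Z)-9,12-dioxooctadeca-10,15-dienoate, ion-paired with protonated catalyst A | CC/C=C\CC=C([O-])/C=C\C(=O)CCCCCCCC(=O)OC(C)(C)C | intermediate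
14 | tert-butyl 8-{(1S,5R)-1-hydroxy-4-oxo-5-[(Z)-pent-2-en-1-yl]cyclopent-2-en-1-yl}octanoate | CC/C=C\C[C@H]1C(=O)C=C[C@]1(CCCCCCCC(=O)OC(C)(C)C)O | intermediate
15 | tert-butyl 8-{(1S,5R)-1-acetoxy-4-oxo-5-[(Z)-pent-2-en-1-yl]cyclopent-2-en-1-yl}octanoate | CC/C=C\C[C@H]1C(=O)C=C[C@]1(CCCCCCCC(=O)OC(C)(C)C)OC(C)=O | intermediate
16 | 8-{(1S,5R)-1-acetoxy-4-oxo-5-[(Z)-pent-2-en-1-yl]cyclopent-2-en-1-yl}octanoic acid | CC/C=C\C[C@H]1C(=O)C=C[C@]1(CCCCCCCC(=O)O)OC(C)=O | target

Total steps: 7. Longest linear sequence: 7.

**Steps most likely to fail**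

Step 6 (the new ring contraction) is the main risk. The γ-hydrogen may be too weakly acidic for the catalyst. Enolate 13 may be protonated to the free enedione, which can re-enolise on the other side and give the regioisomeric cyclopentenone. The product is more acidic than the substrate, so C5 can epimerise (the wanted isomer, with the two chains cis, is probably the less stable one) and retro-aldol can erode the ee. The fallback uses known chemistry and sets out from 10: a Piancatelli rearrangement (ZnCl2, dioxane/H2O, 80 °C) converts the furylcarbinol directly into the racemic hydroxycyclopentenone with hydroxyl trans to pentenyl, that is 14 together with its enantiomer tert-butyl 8-{(1R,5S)-1-hydroxy-4-oxo-5-[(Z)-pent-2-en-1-yl]cyclopent-2-en-1-yl}octanoate F1. Preparative chiral SFC then delivers 14, where the route is rejoined (steps 4 to 6 are skipped).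

Step 3 may be slow, because a primary chloride is a poor electrophile for an ester enolate, 9 can self-condense, and the free carbinol consumes base. The fallback sets out from 4 and puts the ester on before the carbinol. Enolate 9 alkylates the alcohol-free chloride 4 to give tert-butyl 8-(furan-2-yl)octanoate F2. Bromination with N-bromosuccinimide in DMF at 0 °C gives tert-butyl 8-(5-bromofuran-2-yl)octanoate F3. Bromine–magnesium exchange with i-PrMgCl·LiCl in THF at −20 °C, which tolerates the ester, gives [5-(8-tert-butoxy-8-oxooctyl)furan-2-yl]magnesium chloride F4. Addition of F4 to aldehyde 5 at −40 °C returns to the route at 10.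

Step 7 may suffer from slow acylation of the hindered tertiary alcohol, acid-promoted epimerisation at C5, or loss of the tertiary acetate during the TFA stage. The fallback sets out from 14 and inverts the order so that the acetate never meets strong acid. TFA/CH2Cl2 at 0 °C first gives 8-{(1S,5R)-1-hydroxy-4-oxo-5-[(Z)-pent-2-en-1-yl]cyclopent-2-en-1-yl}octanoic acid F5. Excess Ac2O with Sc(OTf)3 at −20 °C then acetylates both the alcohol and the carboxyl group to give the mixed anhydride acetic 8-{(1S,5R)-1-acetoxy-4-oxo-5-[(Z)-pent-2-en-1-yl]cyclopent-2-en-1-yl}octanoic anhydride F6. Stirring in THF/water at rt hydrolyses only the anhydride and gives 16.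

**Further compounds**
F1 | step 6 | tert-butyl 8-{(1R,5S)-1-hydroxy-4-oxo-5-[(Z)-pent-2-en-1-yl]cyclopent-2-en-1-yl}octanoate | CC/C=C\C[C@@H]1C(=O)C=C[C@@]1(CCCCCCCC(=O)OC(C)(C)C)O
F2 | step 3 | tert-butyl 8-(furan-2-yl)octanoate | CC(C)(C)OC(=O)CCCCCCCc1ccco1
F3 | step 3 | tert-butyl 8-(5-bromofuran-2-yl)octanoate | CC(C)(C)OC(=O)CCCCCCCc1ccc(Br)o1
F4 | step 3 | [5-(8-tert-butoxy-8-oxooctyl)furan-2-yl]magnesium chloride | CC(C)(C)OC(=O)CCCCCCCc1ccc([Mg]Cl)o1
F5 | step 7 | 8-{(1S,5R)-1-hydroxy-4-oxo-5-[(Z)-pent-2-en-1-yl]cyclopent-2-en-1-yl}octanoic acid | CC/C=C\C[C@H]1C(=O)C=C[C@]1(CCCCCCCC(=O)O)O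
F6 | step 7 | acetic 8-{(1S,5R)-1-acetoxy-4-oxo-5-[(Z)-pent-2-en-1-yl]cyclopent-2-en-1-yl}octanoic anhydride | CC/C=C\C[C@H]1C(=O)C=C[C@]1(CCCCCCCC(=O)OC(C)=O)OC(C)=O
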